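**Retrosynthetic overview**

1. Feature: on the cyclohexane (C1 = C(CH3)(CH=CHBr), C2 = CHBr, C3 = CH2, C4 = CHCl, C5 = C(CH3)Cl, C6 = CH2) the equatorial C2–Br is antiperiplanar to the C1–C6 bond, and the vinyl carbon on C1 is 1,3-diaxial (cis) to the C5 chlorine, so a C1–CH2–O–C5 bridge can stand in for both.
2. Target 22 ⇐ aldehyde 20 (Takai E-bromo-olefination) ⇐ alcohol 19 ⇐ BCl3 opening of the tertiary C5–O bond of oxabicycle 16, chloride returning on the face the oxygen leaves.
3. 16 ⇐ dienol 13 by Br+-induced bicyclisation: the C1–C6 bond closes the cyclohexane first, then C5–O closes the bridging tetrahydrofuran.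
4. 13 ⇐ Z-dienoate 12 ⇐ α-chloro ketone 10 ⇐ aldehyde 5 (organocatalytic α-chlorination sets C4) ⇐ Still–Gennari olefination of 4,4-dimethoxybutanal 2.

Key step: step 9

Assumption: the 2,5-diphenylpyrrolidine/NCS α-chlorination is taken to give the (R)-2-chloro aldehyde with the (2S,5S) catalyst (chlorine entering anti to the phenyl group that flanks the enamine carbon); if the sense is the opposite, the (2R,5R) catalyst is used and nothing else changes.

**Route**

Step 1
Reactants: 1 methyl 4,4-dimethoxybutanoate
Product: 2 4,4-dimethoxybutanal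
Conditions: DIBAL-H (1.05 equiv), CH2Cl2, −78 °C; then MeOH, aq. Rochelle salt
Reagents that add atoms: none
Why: Partial ester reduction with one equivalent of DIBAL-H at −78 °C, which holds the aldehyde oxidation state until aqueous work-up, while the dimethyl acetal is inert to the hydride.

Step 2
Reactants: 2 4,4-dimethoxybutanal; 3 ethyl 2-[bis(2,2,2-trifluoroethoxy)phosphoryl]propanoate
Product: 4 ethyl (2Z)-6,6-dimethoxy-2-methylhex-2-enoate
Conditions: KHMDS, 18-crown-6, THF, −78 °C
Reagents that add atoms: ethyl 2-[bis(2,2,2-trifluoroethoxy)phosphoryl]propanoate (3), CCOC(=O)C(C)P(=O)(OCC(F)(F)F)OCC(F)(F)F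
Why: Still–Gennari variant of the Horner–Wadsworth–Emmons reaction, in which the bis(trifluoroethyl) phosphonate and a dissociated potassium counter-ion make the elimination fast and kinetically controlled, so the Z-trisubstituted enoate should form; this geometry later places CH2OH cis to the ring bromine.

Step 3
Reactants: 4 ethyl (2Z)-6,6-dimethoxy-2-methylhex-2-enoate
Product: 5 ethyl (2Z)-2-methyl-6-oxohex-2-enoate
Conditions: 1 M aq. HCl, THF, 0 °C → rt
Reagents that add atoms: water, O
Why: Acid-catalysed hydrolysis of a dimethyl acetal, under which the ethyl ester and the Z-trisubstituted alkene are stable.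

Step 4
Reactants: 5 ethyl (2Z)-2-methyl-6-oxohex-2-enoate; 6 N-chlorosuccinimide
Product: 7 ethyl (2Z,5R)-5-chloro-2-methyl-6-oxohex-2-enoate
Conditions: (2S,5S)-2,5-diphenylpyrrolidine (10 mol%), CH2Cl2, 0 °C → rt; pentane, filtration; used without chromatography
Reagents that add atoms: N-chlorosuccinimide (6), O=C1CCC(=O)N1Cl
Why: Organocatalytic α-chlorination of an aldehyde by enamine catalysis, in which the C2-symmetric pyrrolidine shields one face of the E-enamine so that chlorine from NCS enters the other and sets C5 as R (the later ring C4); the product is carried on crude because α-chloro aldehydes epimerise on silica.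

Step 5
Reactants: 7 ethyl (2Z,5R)-5-chloro-2-methyl-6-oxohex-2-enoate; 8 methylmagnesium bromide
Product: 9 ethyl (2Z,5R)-5-chloro-6-hydroxy-2-methylhept-2-enoate (both C6 epimers)
Conditions: THF/Et2O, −78 °C; then pH 7 buffer
Reagents that add atoms: methylmagnesium bromide (8), C[Mg]Br
Why: Grignard 1,2-addition to the aldehyde, which is far more electrophilic than the trisubstituted enoate at −78 °C; the configuration of the new carbinol carbon is irrelevant because it is oxidised in step 6, and the cold neutral quench keeps the chlorohydrin from closing to an epoxide.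

Step 6
Reactants: 9 ethyl (2Z,5R)-5-chloro-6-hydroxy-2-methylhept-2-enoate (both C6 epimers)
Product: 10 ethyl (2Z,5R)-5-chloro-2-methyl-6-oxohept-2-enoate
Conditions: Dess–Martin periodinane, CH2Cl2, 0 °C → rt
Reagents that add atoms: none
Why: Dess–Martin oxidation of a secondary alcohol under non-basic conditions, which should give the α-chloro ketone without enolisation so that C5 keeps its configuration.

Step 7
Reactants: 10 ethyl (2Z,5R)-5-chloro-2-methyl-6-oxohept-2-enoate; 11 Tebbe reagent
Product: 12 ethyl (2Z,5R)-5-chloro-2,6-dimethylhepta-2,6-dienoate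
Conditions: Tebbe reagent (1.2 equiv), pyridine (cat.), THF/toluene, −40 → 0 °C
Reagents that add atoms: Tebbe reagent (11), C=[Ti](C1C=CC=C1)C1C=CC=C1.C[Al](C)Cl
Why: Tebbe methylenation, in which the non-basic titanium methylidene transfers CH2 to the ketone by [2+2] addition and cycloreversion faster than to the ester at low temperature, so the enolisable α-chloro stereocentre and the enoate should be left alone.

Step 8
Reactants: 12 ethyl (2Z,5R)-5-chloro-2,6-dimethylhepta-2,6-dienoate
Product: 13 (2Z,5R)-5-chloro-2,6-dimethylhepta-2,6-dien-1-ol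
Conditions: DIBAL-H (2.5 equiv), CH2Cl2, −78 °C; then aq. Rochelle salt
Reagents that add atoms: none
Why: DIBAL-H 1,2-reduction of the α,β-unsaturated ester to the allylic alcohol with retention of the Z geometry, the secondary allylic chloride not being reduced by DIBAL-H at −78 °C.

Step 9
Reactants: 13 (2Z,5R)-5-chloro-2,6-dimethylhepta-2,6-dien-1-ol; 14 bromodiethylsulfonium bromopentachloroantimonate (BDSB)
Product: 16 (1S,2S,4R,5S)-2-bromo-4-chloro-1,5-dimethyl-6-oxabicyclo[3.2.1]octane, via tertiary cyclohexyl cation 15 (not isolated)
Conditions: BDSB (1.1 equiv), MeNO2, −25 °C, 5 min; then aq. NaHCO3/Na2SO3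
Reagents that add atoms: bromodiethylsulfonium bromopentachloroantimonate (14), CC[S+](Br)CC.Br[Sb-](Cl)(Cl)(Cl)(Cl)Cl
Why: Br+ passes from the sulfonium to the trisubstituted alkene and, through a bromiranium-like chair transition state, the CH2 terminus of the isopropenyl group (ring C6) attacks the tertiary alkene carbon (ring C1) anti to the new C2–Br bond, giving cation 15 at ring C5, which the primary hydroxyl captures with loss of a proton. The closest known reaction type is the bromonium-initiated cation–olefin (polyene-type) cyclisation terminated by a hydroxyl group, as run with BDSB or TBCO on terpenoid dienols. The cyclohexane closes in the 6-endo mode (Markovnikov opening of the bromiranium at its tertiary carbon, both alkene carbons of the nucleophile ending in the ring), and the tetrahydrofuran closes as a five-membered ring by oxygen capture of the cation across the 1,3-diaxial positions, which gives the 6-oxabicyclo[3.2.1]octane. C2 (S) follows from anti addition, which leaves bromine equatorial and antiperiplanar to C1–C6; C1 (S) follows from the Z geometry, which puts CH2OH axial and cis to bromine; C5 (S) is fixed by the tether, since oxygen reaches the cation only from the face of the axial CH2OH arm; all three are tied to the existing C4 centre by the chair in which the C4 chlorine is equatorial and lies in the nodal plane of the reacting π bond, so that it withdraws least from the developing cation. The step needs bromination of the trisubstituted alkene in preference to the isopropenyl alkene, which the allylic chlorine on the latter should secure, and it needs face selection relative to C4–Cl, which rests on Br+ transfer being reversible (diethyl sulfide is present) so that the lower-energy chair decides.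

Step 10
Reactants: 16 (1S,2S,4R,5S)-2-bromo-4-chloro-1,5-dimethyl-6-oxabicyclo[3.2.1]octane; 17 boron trichloride
Product: 19 [(1S,2S,4R,5S)-2-bromo-4,5-dichloro-1,5-dimethylcyclohexyl]methanol, via dichloroborinate ester 18 (not isolated)
Conditions: BCl3 (1 M in CH2Cl2, 2 equiv), CH2Cl2, −78 → −20 °C; then H2O
Reagents that add atoms: boron trichloride (17), ClB(Cl)Cl
Why: Lewis-acid cleavage of an ether by BCl3, in which boron binds the bridging oxygen, the tertiary C5–O bond ionises in preference to the neopentyl CH2–O bond, and chloride is handed back from boron on the face still covered by the CH2O–B arm (front-side, axial return), which should give the C5 chloride with retention, cis to the C1 arm, with Cl axial and CH3 equatorial; water then hydrolyses borinate 18 to the alcohol.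

Step 11
Reactants: 19 [(1S,2S,4R,5S)-2-bromo-4,5-dichloro-1,5-dimethylcyclohexyl]methanol
Product: 20 (1S,2S,4R,5S)-2-bromo-4,5-dichloro-1,5-dimethylcyclohexane-1-carbaldehyde
Conditions: Dess–Martin periodinane, CH2Cl2, rt
Reagents that add atoms: none
Why: Dess–Martin oxidation of the neopentyl primary alcohol to an aldehyde that has no α-hydrogen, so neither epimerisation at C1 nor β-elimination of the C2 bromide can follow.

Step 12
Reactants: 20 (1S,2S,4R,5S)-2-bromo-4,5-dichloro-1,5-dimethylcyclohexane-1-carbaldehyde; 21 bromoform
Product: 22 (1S,2S,4R,5S)-2-bromo-1-[(E)-2-bromoethenyl]-4,5-dichloro-1,5-dimethylcyclohexane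
Conditions: CHBr3, CrBr2 (anhydrous), THF, 0 °C → rt
Reagents that add atoms: bromoform (21), BrC(Br)Br
Why: Takai–Utimoto halo-olefination, in which the geminal dichromium species formed from bromoform adds to the aldehyde and anti-periplanar elimination should give the E-bromoalkene; chromium(II) bromide replaces the chloride so that no chloride can exchange into the vinyl position, and unactivated alkyl halides are not reduced by chromium(II) in THF at this temperature.

**Compound list**

1 | methyl 4,4-dimethoxybutanoate | COC(=O)CCC(OC)OC | starting material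
2 | 4,4-dimethoxybutanal | O=CCCC(OC)OC | intermediate
3 | ethyl 2-[bis(2,2,2-trifluoroethoxy)phosphoryl]propanoate | CCOC(=O)C(C)P(=O)(OCC(F)(F)F)OCC(F)(F)F | starting material
4 | ethyl (2Z)-6,6-dimethoxy-2-methylhex-2-enoate | CCOC(=O)/C(C)=C\CCC(OC)OC | intermediate
5 | ethyl (2Z)-2-methyl-6-oxohex-2-enoate | CCOC(=O)/C(C)=C\CCC=O | intermediate
6 | N-chlorosuccinimide | O=C1CCC(=O)N1Cl | starting material
7 | ethyl (2Z,5R)-5-chloro-2-methyl-6-oxohex-2-enoate | CCOC(=O)/C(C)=C\C[C@@H](Cl)C=O | intermediate
8 | methylmagnesium bromide | C[Mg]Br | starting material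
9 | ethyl (2Z,5R)-5-chloro-6-hydroxy-2-methylhept-2-enoate (both C6 epimers) | CCOC(=O)/C(C)=C\C[C@@H](Cl)C(C)O | intermediate
10 | ethyl (2Z,5R)-5-chloro-2-methyl-6-oxohept-2-enoate | CCOC(=O)/C(C)=C\C[C@@H](Cl)C(C)=O | intermediate
11 | Tebbe reagent, Cp2Ti(μ-CH2)(μ-Cl)AlMe2, written as the titanocene methylidene–Me2AlCl adduct | C=[Ti](C1C=CC=C1)C1C=CC=C1.C[Al](C)Cl | starting material
12 | ethyl (2Z,5R)-5-chloro-2,6-dimethylhepta-2,6-dienoate | CCOC(=O)/C(C)=C\C[C@@H](Cl)C(C)=C | intermediate
13 | (2Z,5R)-5-chloro-2,6-dimethylhepta-2,6-dien-1-ol | C=C(C)[C@H](Cl)C/C=C(/C)CO | intermediate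
14 | bromodiethylsulfonium bromopentachloroantimonate (BDSB) | CC[S+](Br)CC.Br[Sb-](Cl)(Cl)(Cl)(Cl)Cl | starting material
15 | (2R,4S,5S)-4-bromo-2-chloro-5-(hydroxymethyl)-1,5-dimethylcyclohexan-1-ylium (tertiary cyclohexyl cation, not isolated) | C[C+]1C[C@@](C)(CO)[C@@H](Br)C[C@H]1Cl | intermediate
16 | (1S,2S,4R,5S)-2-bromo-4-chloro-1,5-dimethyl-6-oxabicyclo[3.2.1]octane | C[C@]1(O2)C[C@@](C)(C2)[C@@H](Br)C[C@H]1Cl | intermediate
17 | boron trichloride | ClB(Cl)Cl | starting material
18 | [(1S,2S,4R,5S)-2-bromo-4,5-dichloro-1,5-dimethylcyclohexyl]methyl dichloroborinate (not isolated) | C[C@]1(Cl)C[C@@](C)(COB(Cl)Cl)[C@@H](Br)C[C@H]1Cl | intermediate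
19 | [(1S,2S,4R,5S)-2-bromo-4,5-dichloro-1,5-dimethylcyclohexyl]methanol | C[C@]1(Cl)C[C@@](C)(CO)[C@@H](Br)C[C@H]1Cl | intermediate
20 | (1S,2S,4R,5S)-2-bromo-4,5-dichloro-1,5-dimethylcyclohexane-1-carbaldehyde | C[C@]1(Cl)C[C@@](C)(C=O)[C@@H](Br)C[C@H]1Cl | intermediate
21 | bromoform | BrC(Br)Br | starting material
22 | (1S,2S,4R,5S)-2-bromo-1-[(E)-2-bromoethenyl]-4,5-dichloro-1,5-dimethylcyclohexane | C[C@]1(Cl)C[C@@](C)(/C=C/Br)[C@@H](Br)C[C@H]1Cl | target

**Step count and risks**

Total step count: 12. Longest linear sequence: 12 steps, from compound 1.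

Steps most likely to fail:

Step 9. Facial selectivity relative to the C4 chlorine may be poor if Br+ transfer to the trisubstituted alkene turns out to be irreversible, because the face would then be chosen before the chair can sense the chlorine. The chlorine-deactivated isopropenyl group may also attack so slowly that the bromiranium is consumed in other ways. The fallback replaces bromine by a reversible π-acid and sets out from 13. Mercury(II) trifluoroacetate in nitromethane at −20 °C should give, by the same bicyclisation under chair control, [(1S,2S,4R,5S)-4-chloro-1,5-dimethyl-6-oxabicyclo[3.2.1]octan-2-yl]mercury trifluoroacetate F1. Aqueous potassium bromide would exchange this to bromo[(1S,2S,4R,5S)-4-chloro-1,5-dimethyl-6-oxabicyclo[3.2.1]octan-2-yl]mercury F2. Brominative demercuration with Br2 and LiBr in pyridine under oxygen, which proceeds with retention at carbon, then returns to the route at 16.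

Step 10. Ionisation of the C5–O bond is slowed by the neighbouring C4 chlorine, so proton loss from the cation, a hydride shift from C4, or chloride entry from the lower face may overtake front-side chloride return. The fallback turns the tertiary oxygen into a carboxylate leaving group before the C–O bond is broken and sets out from 16. Ruthenium tetroxide oxidation (RuCl3 cat., NaIO4, CCl4/MeCN/H2O) of the only CH2 next to oxygen should give (1S,2S,4R,5S)-2-bromo-4-chloro-1,5-dimethyl-6-oxabicyclo[3.2.1]octan-7-one F3. Thionyl chloride with catalytic zinc chloride would open the tertiary alkyl–oxygen bond of this lactone to (1S,2S,4R,5S)-2-bromo-4,5-dichloro-1,5-dimethylcyclohexane-1-carbonyl chloride F4. Reduction with LiAlH(OtBu)3 in THF at −78 °C then rejoins the route at aldehyde 20, so step 11 is not needed.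

Step 7. The C5 configuration may be lost by enolisation of the α-chloro ketone, the titanium methylidene may attack the ester, or the aluminium Lewis acid may ionise the new allylic chloride. The fallback is a two-step Peterson olefination and sets out from 10. Addition of (trimethylsilyl)methylmagnesium chloride premixed with anhydrous CeCl3 (THF, −78 °C), a non-basic nucleophile that spares the ester, should give ethyl (2Z,5R)-5-chloro-6-hydroxy-2,6-dimethyl-7-(trimethylsilyl)hept-2-enoate F5. Acid-promoted elimination (BF3·OEt2, CH2Cl2, 0 °C) then returns to the route at 12.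

**Further compounds**

F1 | step 9 | [(1S,2S,4R,5S)-4-chloro-1,5-dimethyl-6-oxabicyclo[3.2.1]octan-2-yl]mercury trifluoroacetate | C[C@]1(O2)C[C@@](C)(C2)[C@@H]([Hg]OC(=O)C(F)(F)F)C[C@H]1Cl
F2 | step 9 | bromo[(1S,2S,4R,5S)-4-chloro-1,5-dimethyl-6-oxabicyclo[3.2.1]octan-2-yl]mercury | C[C@]1(O2)C[C@@](C)(C2)[C@@H]([Hg]Br)C[C@H]1Cl
F3 | step 10 | (1S,2S,4R,5S)-2-bromo-4-chloro-1,5-dimethyl-6-oxabicyclo[3.2.1]octan-7-one | C[C@]1(O2)C[C@@](C)(C2=O)[C@@H](Br)C[C@H]1Cl
F4 | step 10 | (1S,2S,4R,5S)-2-bromo-4,5-dichloro-1,5-dimethylcyclohexane-1-carbonyl chloride | C[C@]1(Cl)C[C@@](C)(C(Cl)=O)[C@@H](Br)C[C@H]1Cl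
F5 | step 7 | ethyl (2Z,5R)-5-chloro-6-hydroxy-2,6-dimethyl-7-(trimethylsilyl)hept-2-enoate (both C6 epimers) | CCOC(=O)/C(C)=C\C[C@@H](Cl)C(C)(O)C[Si](C)(C)C
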